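**Retrosynthetic overview**

1. Sikokianin A comes from its penta-O-benzyl ether by a final hydrogenolysis. The descriptors (2S,3S,2''S,3''S) mean 2,3-cis in both rings C, which is the pattern of two syn-aldol units of the same absolute sense on a (3S,3''S)-succinyl core.
2. Key disconnection, made twice: O1–C8a and C4–C4a of each chromanone, leading to an acyclic bis(β-hydroxy amide) and two molecules of 3,5-bis(benzyloxy)benzyne. The two aryne carbons become C8a and C4a, so each ring A arrives preformed and each ring C closes onto it in one operation.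
3. Enabling feature: the alkoxide oxygen on C2 and the amide carbon C4 stand 1,3 on the chain O1–C2–C3–C4 (the four non-aromatic atoms of ring C). The benzyloxy group on C5, beside the triple bond, sends the oxygen to C8a and the carbanion to C4a.
4. The bis(β-hydroxy amide) comes from a cis-fused bis-γ-lactone (a 3,7-dioxabicyclo[3.3.0]octane-2,6-dione, two temporary rings absent from the target). This forms from a double Evans syn-aldol of a succinyl bis-imide with 4-methoxybenzaldehyde and 4-(benzyloxy)benzaldehyde; the bis-imide is assembled from succinic anhydride by two successive N-acylations.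
5. Ring order: rings B (from the aldehydes), then the two temporary γ-lactones (closed, then opened by aminolysis), then both rings C, fused to the incoming rings A, in the key step.

Key step: step 8

Remark on the chemistry: 3,5-bis(benzyloxy)phenol is taken as a purchasable starting material; chromanone numbering is used for all intermediates (O1, C2, C3, C4, C4a, C5 to C8, C8a for the half with the 4-methoxyphenyl group, the same locants with a double prime for the other half).

**Route**

Step 1
Reactants: 1 3,5-bis(benzyloxy)phenol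
Product: 2 3,5-bis(benzyloxy)phenyl N-isopropylcarbamate
Conditions: i-PrNCO (1.5 equiv), Et3N (0.2 equiv), CH2Cl2, 23 °C
Reagents that add atoms: isopropyl isocyanate CC(C)N=C=O
Why: Base-catalysed addition of the phenol O–H to the isocyanate (carbamoylation) should install the secondary carbamate needed as directing group for the ortho-metalation and creates no stereocenter.

Step 2
Reactants: 2 3,5-bis(benzyloxy)phenyl N-isopropylcarbamate
Product: 6 3,5-bis(benzyloxy)-2-(trimethylsilyl)phenyl N-isopropylcarbamate, via N-silyl carbamate 3 (not isolated), via ortho-lithiated N-silyl carbamate 4 (not isolated), via N-silyl ortho-silyl carbamate 5 (not isolated)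
Conditions: TBSOTf, TMEDA, Et2O, 0 to 23 °C; n-BuLi, TMEDA, −78 °C; Me3SiCl, −78 to 23 °C; aq. NaHSO4
Reagents that add atoms: chlorotrimethylsilane C[Si](C)(C)Cl
Why: Directed ortho-metalation: after N-silylation the O-carbamate should direct n-BuLi to C2, which is also flanked by the C3 benzyloxy group, and the aryllithium is silylated by Me3SiCl while the N-silyl group is lost on acidic work-up; no stereocenter is formed.

Step 3
Reactants: 6 3,5-bis(benzyloxy)-2-(trimethylsilyl)phenyl N-isopropylcarbamate
Product: 8 3,5-bis(benzyloxy)-2-(trimethylsilyl)phenyl trifluoromethanesulfonate, via silylphenol 7 (not isolated)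
Conditions: DBU, Et2NH, MeCN, 40 °C; then PhNTf2, 23 °C
Reagents that add atoms: N-phenylbis(trifluoromethanesulfonimide) O=S(=O)(N(c1ccccc1)S(=O)(=O)C(F)(F)F)C(F)(F)F
Why: E1cB cleavage of the secondary carbamate (the isocyanate is trapped by Et2NH) should free the hindered phenoxide, which is sulfonylated in the same flask to the 2-(trimethylsilyl)aryl triflate aryne precursor without loss of the C–Si bond.

Step 4
Reactants: 9 (S)-4-benzyl-1,3-oxazolidin-2-one; 10 succinic anhydride (oxolane-2,5-dione)
Product: 13 4-[(4S)-4-benzyl-2-oxo-1,3-oxazolidin-3-yl]-4-oxobutanoic acid, via lithium oxazolidinonide 11 (not isolated), via lithium carboxylate 12 (not isolated)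
Conditions: n-BuLi (1.0 equiv), THF, −78 °C; then 10 (1.1 equiv), −78 to 0 °C; aq. HCl (1 M)
Reagents that add atoms: none
Why: N-Acylation of the lithiated Evans oxazolidinone by ring opening of the cyclic anhydride should stop cleanly at the mono-imide, because the carboxylate 12 that forms is not an acylating agent, and the auxiliary stereocenter is untouched.

Step 5
Reactants: 13 4-[(4S)-4-benzyl-2-oxo-1,3-oxazolidin-3-yl]-4-oxobutanoic acid; 9 (S)-4-benzyl-1,3-oxazolidin-2-one
Product: 15 1,4-bis[(4S)-4-benzyl-2-oxo-1,3-oxazolidin-3-yl]butane-1,4-dione, via mixed pivalic anhydride 14 (not isolated)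
Conditions: PivCl (1.1 equiv), Et3N (2.5 equiv), THF, −20 °C; then LiCl (1.2 equiv), 9 (1.05 equiv), −20 to 23 °C
Reagents that add atoms: none
Why: Mixed-anhydride N-acylation of an oxazolidinone (pivaloyl chloride activation, LiCl and Et3N as the mild base system) should deliver the second auxiliary to the unhindered succinyl carbonyl of 14 rather than to the pivaloyl carbonyl and give the C2-symmetric bis-imide with both auxiliary stereocenters untouched.

Step 6
Reactants: 15 1,4-bis[(4S)-4-benzyl-2-oxo-1,3-oxazolidin-3-yl]butane-1,4-dione; 16 4-methoxybenzaldehyde; 17 4-(benzyloxy)benzaldehyde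
Product: 23 (1S,4S,5S,8S)-4-[4-(benzyloxy)phenyl]-8-(4-methoxyphenyl)-3,7-dioxabicyclo[3.3.0]octane-2,6-dione, via mono boron enolate 18 (not isolated), via mono boron aldolate 19 (not isolated), via aldolate-enolate 20 (not isolated), via bis(boron aldolate) 21 (not isolated), via bis-aldol diol 22 (not isolated)
Conditions: Bu2BOTf (1.05 equiv), i-Pr2NEt (1.2 equiv), CH2Cl2, 0 °C; 16 (1.0 equiv), −78 to 0 °C; Bu2BOTf (1.3 equiv), i-Pr2NEt (1.5 equiv), 0 °C; 17 (1.5 equiv), −78 to 0 °C; pH 7 buffer, MeOH, 30% H2O2, 0 °C; then DMAP (0.1 equiv), CH2Cl2, 23 °C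
Reagents that add atoms: none
Why: Two consecutive Evans syn-aldol reactions through Z-dibutylboron enolates in Zimmerman–Traxler chairs, each aldehyde adding to the enolate face turned away from the benzyl group of its (S)-auxiliary, should set C3 and C2 and then C3'' and C2'' as (S) with the first boron aldolate acting as protection during the second enolisation, after which both carbinols acylate the distal imides (5-exo-trig) to the cis-fused exo,exo bis-γ-lactone and release both auxiliaries.

Step 7
Reactants: 23 (1S,4S,5S,8S)-4-[4-(benzyloxy)phenyl]-8-(4-methoxyphenyl)-3,7-dioxabicyclo[3.3.0]octane-2,6-dione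
Product: 24 (2S,3S)-2-[(S)-hydroxy(4-methoxyphenyl)methyl]-3-{(S)-[4-(benzyloxy)phenyl](hydroxy)methyl}-1,4-di(pyrrolidin-1-yl)butane-1,4-dione
Conditions: pyrrolidine (5 equiv), AlMe3 (5 equiv), CH2Cl2, 0 to 23 °C; aq. KNaC4H4O6 (potassium sodium tartrate)
Reagents that add atoms: pyrrolidine C1CCNC1
Why: Aluminium-amide aminolysis of both γ-lactones should give the bis(β-hydroxy amide) without touching any bond at the four stereocenters, so each carbinol oxygen ends up 1,3 to an amide carbonyl.

Step 8
Reactants: 24 (2S,3S)-2-[(S)-hydroxy(4-methoxyphenyl)methyl]-3-{(S)-[4-(benzyloxy)phenyl](hydroxy)methyl}-1,4-di(pyrrolidin-1-yl)butane-1,4-dione; 8 3,5-bis(benzyloxy)-2-(trimethylsilyl)phenyl trifluoromethanesulfonate (two molecules)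
Product: 28 (2S,3S,2''S,3''S)-5,7,5'',7''-tetrakis(benzyloxy)-2''-[4-(benzyloxy)phenyl]-2-(4-methoxyphenyl)-3,3''-bichromane-4,4''-dione (penta-O-benzyl sikokianin A), via disodium dialkoxide 25 (not isolated), via 3,5-bis(benzyloxy)benzyne 26 (not isolated), via bis(hemiaminal alkoxide) 27 (not isolated)
Conditions: NaH (2.2 equiv), THF, 0 °C; then 8 (3.0 equiv), CsF (8 equiv), THF, 23 to 50 °C; then aq. NH4Cl, 0 °C
Reagents that add atoms: second molecule of aryne precursor 8 FC(F)(F)S(=O)(=O)Oc1cc(OCc2ccccc2)cc(OCc2ccccc2)c1[Si](C)(C)C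
Why: Proposed new method: each of the two C2 alkoxides of 25 should add to its own molecule of 3,5-bis(benzyloxy)benzyne 26 (two molecules of 8 are consumed per molecule of 24) at the aryne carbon remote from the flanking benzyloxy group, which forms the O1–C8a bond and leaves the carbanion on C4a, ortho to that oxygen and inductively stabilised by it; this aryl anion then attacks the pyrrolidine amide carbon C4, which sits 1,3 to the oxygen, and so closes ring C as the tetrahedral hemiaminal alkoxide 27 that collapses to the ketone only on quench. The closest known reaction type is the CsF-mediated annulation of arynes by methyl salicylates to xanthones (O-arylation, then acylation of the aryl anion), together with aryne acyl-alkylation; it has not been shown for aliphatic β-oxido amides. Each ring C closes by a formal [4+2] annulation of the four-atom unit O1–C2–C3–C4 onto C8a/C4a, the second bond through a 6-exo-trig acyl addition that is favoured over the 7-membered attack on the distal amide. No stereocenter is created: C2 and C2'' keep their configuration because only the O–H bond is engaged, and C3 and C3'' cannot enolise because no ketone exists under the basic conditions, so the syn-aldol pattern becomes the 2,3-cis pattern of both rings. The step needs regioselective addition to the unsymmetrical aryne (secured by the C5 benzyloxy group beside the triple bond) and an aryl anion that acylates faster than it is protonated (secured by NaH, which leaves only H2, and by THF as a non-acidic solvent); arylating the oxygen before any ketone is present also excludes retro-aldol cleavage.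

Step 9
Reactants: 28 (2S,3S,2''S,3''S)-5,7,5'',7''-tetrakis(benzyloxy)-2''-[4-(benzyloxy)phenyl]-2-(4-methoxyphenyl)-3,3''-bichromane-4,4''-dione
Product: 29 Sikokianin A
Conditions: H2 (1 atm), 10% Pd/C, EtOAc/THF, 23 °C
Reagents that add atoms: none
Why: Heterogeneous hydrogenolysis of the five benzyl ethers under neutral conditions should free the phenols without enolising C3 or C3'', so the cis,cis configuration and the aryl methyl ether are kept.

**Compound list**

1 | 3,5-bis(benzyloxy)phenol | Oc1cc(OCc2ccccc2)cc(OCc2ccccc2)c1 | starting material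
2 | 3,5-bis(benzyloxy)phenyl N-isopropylcarbamate | CC(C)NC(=O)Oc1cc(OCc2ccccc2)cc(OCc2ccccc2)c1 | intermediate
3 | N-(tert-butyldimethylsilyl) derivative of 2 | CC(C)N(C(=O)Oc1cc(OCc2ccccc2)cc(OCc2ccccc2)c1)[Si](C)(C)C(C)(C)C | intermediate
4 | 2-lithio derivative of 3 | CC(C)N(C(=O)Oc1cc(OCc2ccccc2)cc(OCc2ccccc2)c1[Li])[Si](C)(C)C(C)(C)C | intermediate
5 | N-(tert-butyldimethylsilyl)-2-(trimethylsilyl) carbamate | CC(C)N(C(=O)Oc1cc(OCc2ccccc2)cc(OCc2ccccc2)c1[Si](C)(C)C)[Si](C)(C)C(C)(C)C | intermediate
6 | 3,5-bis(benzyloxy)-2-(trimethylsilyl)phenyl N-isopropylcarbamate | CC(C)NC(=O)Oc1cc(OCc2ccccc2)cc(OCc2ccccc2)c1[Si](C)(C)C | intermediate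
7 | 3,5-bis(benzyloxy)-2-(trimethylsilyl)phenol (formed as its DBU salt) | Oc1cc(OCc2ccccc2)cc(OCc2ccccc2)c1[Si](C)(C)C | intermediate
8 | 3,5-bis(benzyloxy)-2-(trimethylsilyl)phenyl trifluoromethanesulfonate | FC(F)(F)S(=O)(=O)Oc1cc(OCc2ccccc2)cc(OCc2ccccc2)c1[Si](C)(C)C | intermediate
9 | (S)-4-benzyl-1,3-oxazolidin-2-one | O=C1N[C@@H](Cc2ccccc2)CO1 | starting material
10 | succinic anhydride (oxolane-2,5-dione) | O=C1CCC(=O)O1 | starting material
11 | lithium salt of 9 (N-lithio) | [Li]N1[C@@H](Cc2ccccc2)COC1=O | intermediate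
12 | lithium 4-[(4S)-4-benzyl-2-oxo-1,3-oxazolidin-3-yl]-4-oxobutanoate | [Li+].[O-]C(=O)CCC(=O)N1[C@@H](Cc2ccccc2)COC1=O | intermediate
13 | 4-[(4S)-4-benzyl-2-oxo-1,3-oxazolidin-3-yl]-4-oxobutanoic acid | OC(=O)CCC(=O)N1[C@@H](Cc2ccccc2)COC1=O | intermediate
14 | mixed pivalic anhydride of 13 | CC(C)(C)C(=O)OC(=O)CCC(=O)N1[C@@H](Cc2ccccc2)COC1=O | intermediate
15 | 1,4-bis[(4S)-4-benzyl-2-oxo-1,3-oxazolidin-3-yl]butane-1,4-dione | O=C(CCC(=O)N1[C@@H](Cc2ccccc2)COC1=O)N1[C@@H](Cc2ccccc2)COC1=O | intermediate
16 | 4-methoxybenzaldehyde | COc1ccc(C=O)cc1 | starting material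
17 | 4-(benzyloxy)benzaldehyde | O=Cc1ccc(OCc2ccccc2)cc1 | starting material
18 | mono Z-dibutylboron enolate of 15 | CCCCB(CCCC)O/C(=C\CC(=O)N1[C@@H](Cc2ccccc2)COC1=O)N1[C@@H](Cc2ccccc2)COC1=O | intermediate
19 | dibutylboron aldolate of the first syn-aldol (2S,3S; 4-methoxyphenyl carbinol) | COc1ccc(cc1)[C@@H](OB(CCCC)CCCC)[C@@H](C(=O)N1[C@@H](Cc2ccccc2)COC1=O)CC(=O)N1[C@@H](Cc2ccccc2)COC1=O | intermediate
20 | Z-dibutylboron enolate of 19 at the second imide | COc1ccc(cc1)[C@@H](OB(CCCC)CCCC)[C@@H](C(=O)N1[C@@H](Cc2ccccc2)COC1=O)/C=C(\OB(CCCC)CCCC)N1[C@@H](Cc2ccccc2)COC1=O | intermediate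
21 | bis(dibutylboron aldolate) of the double syn-aldol | COc1ccc(cc1)[C@@H](OB(CCCC)CCCC)[C@@H](C(=O)N1[C@@H](Cc2ccccc2)COC1=O)[C@H](C(=O)N1[C@@H](Cc2ccccc2)COC1=O)[C@H](OB(CCCC)CCCC)c1ccc(OCc2ccccc2)cc1 | intermediate
22 | (2S,3S)-1,4-bis[(4S)-4-benzyl-2-oxo-1,3-oxazolidin-3-yl]-2-[(S)-hydroxy(4-methoxyphenyl)methyl]-3-{(S)-[4-(benzyloxy)phenyl](hydroxy)methyl}butane-1,4-dione | COc1ccc(cc1)[C@@H](O)[C@@H](C(=O)N1[C@@H](Cc2ccccc2)COC1=O)[C@H](C(=O)N1[C@@H](Cc2ccccc2)COC1=O)[C@H](O)c1ccc(OCc2ccccc2)cc1 | intermediate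
23 | (1S,4S,5S,8S)-4-[4-(benzyloxy)phenyl]-8-(4-methoxyphenyl)-3,7-dioxabicyclo[3.3.0]octane-2,6-dione (cis-fused, both aryl groups exo) | COc1ccc(cc1)[C@H]1OC(=O)[C@H]2[C@@H]1C(=O)O[C@@H]2c1ccc(OCc2ccccc2)cc1 | intermediate
24 | (2S,3S)-2-[(S)-hydroxy(4-methoxyphenyl)methyl]-3-{(S)-[4-(benzyloxy)phenyl](hydroxy)methyl}-1,4-di(pyrrolidin-1-yl)butane-1,4-dione | COc1ccc(cc1)[C@@H](O)[C@@H](C(=O)N1CCCC1)[C@H](C(=O)N1CCCC1)[C@H](O)c1ccc(OCc2ccccc2)cc1 | intermediate
25 | disodium dialkoxide of 24 | COc1ccc(cc1)[C@@H]([O-])[C@@H](C(=O)N1CCCC1)[C@H](C(=O)N1CCCC1)[C@H]([O-])c1ccc(OCc2ccccc2)cc1.[Na+].[Na+] | intermediate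
26 | 3,5-bis(benzyloxy)benzyne | C1#CC(OCc2ccccc2)=CC(OCc2ccccc2)=C1 | intermediate
27 | bis(hemiaminal alkoxide): 28 with each C4 ketone as C(O−)(pyrrolidin-1-yl), disodium salt | COc1ccc([C@H]2Oc3cc(OCc4ccccc4)cc(OCc4ccccc4)c3C([O-])(N3CCCC3)[C@H]2[C@@H]2C([O-])(N3CCCC3)c3c(OCc4ccccc4)cc(OCc4ccccc4)cc3O[C@@H]2c2ccc(OCc3ccccc3)cc2)cc1.[Na+].[Na+] | intermediate
28 | (2S,3S,2''S,3''S)-5,7,5'',7''-tetrakis(benzyloxy)-2''-[4-(benzyloxy)phenyl]-2-(4-methoxyphenyl)-3,3''-bichromane-4,4''-dione | COc1ccc([C@H]2Oc3cc(OCc4ccccc4)cc(OCc4ccccc4)c3C(=O)[C@H]2[C@@H]2C(=O)c3c(OCc4ccccc4)cc(OCc4ccccc4)cc3O[C@@H]2c2ccc(OCc3ccccc3)cc2)cc1 | intermediate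
29 | Sikokianin A | COc1ccc([C@H]2Oc3cc(O)cc(O)c3C(=O)[C@H]2[C@@H]2C(=O)c3c(O)cc(O)cc3O[C@@H]2c2ccc(O)cc2)cc1 | target

**Step count and risks**

Total step count: 9. Longest linear sequence: 6 steps (steps 4 to 9); the aryne branch (steps 1 to 3, then 8 and 9) is 5 steps long.

Steps most likely to fail:

1. Step 8 (proposed new method). The C4a aryl anion may be protonated (adventitious water, the substrate) before it acylates, so that plain aryl ethers form. The benzylic alkoxide may instead transfer hydride to the aryne, or attack the sulfonyl group of 8. The fallback uses known chemistry and runs from 24 back to 28. The free diol 24 is O-arylated with 8 and CsF in MeCN, where the aryl anion is protonated on purpose (fluoride-mediated insertion of the aryne into the O–H bonds). This gives the bis(aryl ether) (2S,3S)-2-{(S)-[3,5-bis(benzyloxy)phenoxy](4-methoxyphenyl)methyl}-3-{(S)-[4-(benzyloxy)phenyl][3,5-bis(benzyloxy)phenoxy]methyl}-1,4-di(pyrrolidin-1-yl)butane-1,4-dione F1. Both tertiary amides of F1 are then activated with Tf2O and 2-chloropyridine (CH2Cl2, −78 to 0 °C), so that each electron-rich aryl ether ring attacks its own activated amide ortho to the ether oxygen (intramolecular Friedel–Crafts acylation). Aqueous NaHCO3 hydrolyses the two ketiminium ions to 28. In this variant the O1–C8a bonds are made first and the rings are closed by the C4–C4a bonds.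

2. Step 6. Mono-enolisation of 15 may be unselective, giving homo-double-aldol products. The first aldolate may lactonise onto the distal imide before the second enolisation, which would expel the second auxiliary and leave only substrate control. The second aldol of the branched enolate may be sluggish. The fallback runs from 9 back to 23 and installs the two auxiliaries around the two aldol reactions one after the other. Compound 9 is acylated with mono-tert-butyl succinate (PivCl, Et3N, LiCl, THF) to tert-butyl 4-[(4S)-4-benzyl-2-oxo-1,3-oxazolidin-3-yl]-4-oxobutanoate F2. An Evans syn-aldol with 16 gives the β-hydroxy imide F3, which cannot lactonise onto the tert-butyl ester. TBSOTf and 2,6-lutidine give the silyl ether F4. Me3SiOTf and 2,6-lutidine cleave the tert-butyl ester to the acid F5. PivCl and Et3N, then 11, give the silyl-protected bis-imide F6. A second Evans syn-aldol with 17 gives the mono-silylated double aldol F7. HF·pyridine removes the silyl group and both carbinols lactonise to 23.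

3. Step 9. Hydrogenolysis of the benzylic C2–O1 and C2''–O1'' bonds (ring opening to dihydrochalcones) may compete with debenzylation, or the reaction may stall before all five benzyl groups are gone. The fallback runs from 28 to 29 without a new compound. It is a non-reductive debenzylation with BCl3 and pentamethylbenzene as cation scavenger (CH2Cl2, −78 °C). This cleaves the aryl benzyl ethers by Lewis-acid-assisted benzyl transfer to the scavenger and should leave the aryl methyl ether and the C2–O bonds intact at this temperature.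

**Further compounds**

F1 | step 8 | (2S,3S)-2-{(S)-[3,5-bis(benzyloxy)phenoxy](4-methoxyphenyl)methyl}-3-{(S)-[4-(benzyloxy)phenyl][3,5-bis(benzyloxy)phenoxy]methyl}-1,4-di(pyrrolidin-1-yl)butane-1,4-dione | COc1ccc(cc1)[C@@H](Oc1cc(OCc2ccccc2)cc(OCc2ccccc2)c1)[C@@H](C(=O)N1CCCC1)[C@H](C(=O)N1CCCC1)[C@H](Oc1cc(OCc2ccccc2)cc(OCc2ccccc2)c1)c1ccc(OCc2ccccc2)cc1
F2 | step 6 | tert-butyl 4-[(4S)-4-benzyl-2-oxo-1,3-oxazolidin-3-yl]-4-oxobutanoate | CC(C)(C)OC(=O)CCC(=O)N1[C@@H](Cc2ccccc2)COC1=O
F3 | step 6 | tert-butyl (3S)-3-{[(4S)-4-benzyl-2-oxo-1,3-oxazolidin-3-yl]carbonyl}-4-hydroxy-4-(4-methoxyphenyl)butanoate, (4S) carbinol | COc1ccc(cc1)[C@@H](O)[C@@H](C(=O)N1[C@@H](Cc2ccccc2)COC1=O)CC(=O)OC(C)(C)C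
F4 | step 6 | tert-butyldimethylsilyl ether of F3 | COc1ccc(cc1)[C@@H](O[Si](C)(C)C(C)(C)C)[C@@H](C(=O)N1[C@@H](Cc2ccccc2)COC1=O)CC(=O)OC(C)(C)C
F5 | step 6 | carboxylic acid from F4 | COc1ccc(cc1)[C@@H](O[Si](C)(C)C(C)(C)C)[C@@H](C(=O)N1[C@@H](Cc2ccccc2)COC1=O)CC(=O)O
F6 | step 6 | silyl-protected mono-aldol bis-imide | COc1ccc(cc1)[C@@H](O[Si](C)(C)C(C)(C)C)[C@@H](C(=O)N1[C@@H](Cc2ccccc2)COC1=O)CC(=O)N1[C@@H](Cc2ccccc2)COC1=O
F7 | step 6 | mono-silylated double syn-aldol bis-imide | COc1ccc(cc1)[C@@H](O[Si](C)(C)C(C)(C)C)[C@@H](C(=O)N1[C@@H](Cc2ccccc2)COC1=O)[C@H](C(=O)N1[C@@H](Cc2ccccc2)COC1=O)[C@H](O)c1ccc(OCc2ccccc2)cc1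
F0 | step 9 | none | none
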